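## Retrosynthetic overview

- The target is cut at the ester C–O bond and the cinnamate C=C bond. This gives (S)-toddalolactone (the coumarin diol) and 6-hydroxy-2,4-dimethoxy-3-prenylbenzaldehyde, joined in one pot by Ph3P=C=C=O (esterification, then E-selective Wittig).
- The coumarin diol comes from a salicylaldehyde (Wittig/lactonisation), that from a phenol (ortho-formylation), and the phenol OH from Ir-catalysed C–H borylation/oxidation.
- Key C–C bond: C2–C3 of the diol side chain. A configurationally stable α-carbamoyloxy carbanion (a carbinol carbon with inverted polarity, made with s-BuLi/(+)-sparteine) adds to acetone and sets the (S) centre in the same event.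
- The carbamate comes from 2-lithio-1,3-dimethoxybenzene (oxirane, then carbamoyl chloride); the prenyl arene comes from 2,6-dimethoxyphenylmagnesium bromide and prenyl bromide.
- Ring order: both benzene rings are bought (1,3-dimethoxybenzene and its 2-bromo derivative); the only ring formed is the pyranone ring of the coumarin (step 6).

Assumption: the SMILES encodes (S) at the acylated carbinol carbon; (+)-sparteine is treated as a purchasable, recoverable chiral ligand.

## Route

Step 1
Reactants: 1 1,3-dimethoxybenzene; 2 oxirane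
Product: 5 2-(2,6-dimethoxyphenyl)ethyl N,N-di(propan-2-yl)carbamate, via 2,6-dimethoxyphenyllithium 3 (not isolated), via lithium 2-(2,6-dimethoxyphenyl)ethanolate 4 (not isolated)
Conditions: n-BuLi, THF, 0 °C to rt; oxirane (THF solution), −20 °C to rt; then iPr2NCOCl, reflux
Reagents that add atoms: N,N-diisopropylcarbamoyl chloride, CC(C)N(C(C)C)C(=O)Cl
Why: Directed ortho-metalation at the position between the two methoxy groups, SN2 opening of oxirane by the aryllithium and O-carbamoylation of the resulting lithium alkoxide give the Hoppe carbamate in one pot; no stereocentre is formed.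

Step 2
Reactants: 5 2-(2,6-dimethoxyphenyl)ethyl N,N-di(propan-2-yl)carbamate; 6 acetone
Product: 8 (2S)-1-(2,6-dimethoxyphenyl)-3-hydroxy-3-methylbutan-2-yl N,N-di(propan-2-yl)carbamate, via (R)-α-lithio carbamate 7 (not isolated)
Conditions: s-BuLi (1.3 equiv), (+)-sparteine (1.3 equiv), Et2O, −78 °C, 5 h; acetone, −78 °C; AcOH, −78 °C
Reagents that add atoms: none
Why: Hoppe sparteine-mediated asymmetric lithiation–substitution: s-BuLi/(+)-sparteine removes the pro-R proton next to the carbamate oxygen to give a configurationally stable, dipole-stabilised α-oxy carbanion (a d1 reagent), which adds to the acetone carbonyl with retention, so the diol C–C bond and the (S) centre are made together ((−)-sparteine is known to give the mirror-image lithio species).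

Step 3
Reactants: 8 (2S)-1-(2,6-dimethoxyphenyl)-3-hydroxy-3-methylbutan-2-yl N,N-di(propan-2-yl)carbamate
Product: 10 (2S)-3-hydroxy-1-(4-hydroxy-2,6-dimethoxyphenyl)-3-methylbutan-2-yl N,N-di(propan-2-yl)carbamate, via aryl pinacol boronate 9 (not isolated)
Conditions: B2pin2 (1.1 equiv), [Ir(OMe)(cod)]2 (1.5 mol %), 4,4′-di-tert-butyl-2,2′-bipyridine (3 mol %), THF, 80 °C; then 30% aq. H2O2, NaOH, 0 °C
Reagents that add atoms: hydrogen peroxide, OO
Why: Sterically governed Ir-catalysed arene C–H borylation occurs only at the ring C–H with no ortho substituent (para to the side chain), and peroxide oxidation of the C–B bond gives the phenol; the carbamate and the stereocentre are untouched.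

Step 4
Reactants: 10 (2S)-3-hydroxy-1-(4-hydroxy-2,6-dimethoxyphenyl)-3-methylbutan-2-yl N,N-di(propan-2-yl)carbamate
Product: 11 4-[(2S)-2,3-dihydroxy-3-methylbutyl]-3,5-dimethoxyphenol
Conditions: LiAlH4 (5 equiv), THF, reflux; then 1 M HCl, 0 °C
Reagents that add atoms: none
Why: Hydride reduction is the standard removal of the N,N-diisopropylcarbamoyl group and breaks only the carbonyl C–O bond, so the carbinol configuration is retained.

Step 5
Reactants: 11 4-[(2S)-2,3-dihydroxy-3-methylbutyl]-3,5-dimethoxyphenol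
Product: 12 3-[(2S)-2,3-dihydroxy-3-methylbutyl]-6-hydroxy-2,4-dimethoxybenzaldehyde
Conditions: MgCl2, Et3N, (CH2O)n, MeCN, reflux; then 1 M HCl
Reagents that add atoms: paraformaldehyde (as formaldehyde), C=O
Why: Magnesium-phenoxide-directed ortho-formylation (Casnati–Skattebøl) goes only ortho to the phenol, the two ortho positions are equivalent by symmetry, and the aliphatic diol is inert under the basic conditions.

Step 6
Reactants: 12 3-[(2S)-2,3-dihydroxy-3-methylbutyl]-6-hydroxy-2,4-dimethoxybenzaldehyde; 13 ethyl (triphenylphosphoranylidene)acetate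
Product: 16 6-[(2S)-2,3-dihydroxy-3-methylbutyl]-5,7-dimethoxy-2H-chromen-2-one ((S)-toddalolactone), via ethyl (E)-2-hydroxycinnamate 14 (not isolated), via ethyl (Z)-2-hydroxycinnamate 15 (not isolated)
Conditions: PhNEt2, reflux (215 °C), 4 h
Reagents that add atoms: none
Why: Wittig olefination of the salicylaldehyde with the stabilised ylide, then thermal E-to-Z isomerisation and lactonisation (the classical coumarin synthesis), closes the pyranone ring without touching the remote stereocentre.

Step 7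
Reactants: 17 2-bromo-1,3-dimethoxybenzene; 18 1-bromo-3-methylbut-2-ene (prenyl bromide)
Product: 20 1,3-dimethoxy-2-(3-methylbut-2-en-1-yl)benzene, via 2,6-dimethoxyphenylmagnesium bromide 19 (not isolated)
Conditions: Mg turnings, THF, reflux; then prenyl bromide, CuBr·SMe2 (5 mol %), −20 °C to rt
Reagents that add atoms: none
Why: Magnesium insertion into the aryl bromide gives the aryl Grignard reagent, and its copper-catalysed SN2 allylation (Kumada-type coupling) with the primary allylic bromide gives the linear prenyl arene, because the two ortho methoxy groups block attack at the tertiary allyl terminus; no stereocentre is formed.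

Step 8
Reactants: 20 1,3-dimethoxy-2-(3-methylbut-2-en-1-yl)benzene
Product: 22 3,5-dimethoxy-4-(3-methylbut-2-en-1-yl)phenol, via aryl pinacol boronate 21 (not isolated)
Conditions: B2pin2 (0.7 equiv), [Ir(OMe)(cod)]2 (1.5 mol %), 4,4′-di-tert-butyl-2,2′-bipyridine (3 mol %), THF, 80 °C; then 30% aq. H2O2, NaOH, 0 °C
Reagents that add atoms: hydrogen peroxide, OO
Why: The same sterically governed Ir-catalysed C–H borylation/oxidation hydroxylates the only unhindered ring position, while the trisubstituted alkene is a poor substrate for Ir–H addition and is not epoxidised by alkaline peroxide.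

Step 9
Reactants: 22 3,5-dimethoxy-4-(3-methylbut-2-en-1-yl)phenol
Product: 23 6-hydroxy-2,4-dimethoxy-3-(3-methylbut-2-en-1-yl)benzaldehyde
Conditions: MgCl2, Et3N, (CH2O)n, MeCN, reflux; then 1 M HCl
Reagents that add atoms: paraformaldehyde (as formaldehyde), C=O
Why: Casnati–Skattebøl ortho-formylation of the symmetric phenol gives a single salicylaldehyde, and the prenyl group is inert to the mild base.

Step 10
Reactants: 16 6-[(2S)-2,3-dihydroxy-3-methylbutyl]-5,7-dimethoxy-2H-chromen-2-one; 24 (triphenylphosphoranylidene)ethenone (Bestmann ylide); 23 6-hydroxy-2,4-dimethoxy-3-(3-methylbut-2-en-1-yl)benzaldehyde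
Product: 26 (2S)-1-(5,7-dimethoxy-2-oxo-2H-chromen-6-yl)-3-hydroxy-3-methylbutan-2-yl (2E)-3-[6-hydroxy-2,4-dimethoxy-3-(3-methylbut-2-en-1-yl)phenyl]prop-2-enoate (CNP0079106.1), via phosphoranylidene acetate 25 (not isolated)
Conditions: 16 + 24 (1.0 equiv), toluene, 90 °C, 3 h; then 23, 70 °C, 12 h, dark
Reagents that add atoms: none
Why: Bestmann three-component coupling: the secondary hydroxyl (far more reactive than the tertiary one) adds to the cumulated ylide to give a stabilised phosphoranylidene acetate, whose Wittig reaction with the salicylaldehyde is E-selective, leaves the phenol free (the E geometry prevents lactonisation) and does not involve the carbinol stereocentre.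

## Compound list

1 | 1,3-dimethoxybenzene | COc1cccc(OC)c1 | starting material
2 | oxirane | C1CO1 | starting material
3 | 2,6-dimethoxyphenyllithium | [Li]c1c(OC)cccc1OC | intermediate
4 | lithium 2-(2,6-dimethoxyphenyl)ethanolate | [Li+].[O-]CCc1c(OC)cccc1OC | intermediate
5 | 2-(2,6-dimethoxyphenyl)ethyl N,N-di(propan-2-yl)carbamate | CC(C)N(C(C)C)C(=O)OCCc1c(OC)cccc1OC | intermediate
6 | acetone | CC(C)=O | starting material
7 | (1R)-1-lithio-2-(2,6-dimethoxyphenyl)ethyl N,N-di(propan-2-yl)carbamate, as its (+)-sparteine complex | CC(C)N(C(C)C)C(=O)O[C@@H](Cc1c(OC)cccc1OC)[Li] | intermediate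
8 | (2S)-1-(2,6-dimethoxyphenyl)-3-hydroxy-3-methylbutan-2-yl N,N-di(propan-2-yl)carbamate | CC(C)N(C(C)C)C(=O)O[C@@H](Cc1c(OC)cccc1OC)C(C)(C)O | intermediate
9 | (2S)-1-[2,6-dimethoxy-4-(4,4,5,5-tetramethyl-1,3,2-dioxaborolan-2-yl)phenyl]-3-hydroxy-3-methylbutan-2-yl N,N-di(propan-2-yl)carbamate | CC(C)N(C(C)C)C(=O)O[C@@H](Cc1c(OC)cc(B2OC(C)(C)C(C)(C)O2)cc1OC)C(C)(C)O | intermediate
10 | (2S)-3-hydroxy-1-(4-hydroxy-2,6-dimethoxyphenyl)-3-methylbutan-2-yl N,N-di(propan-2-yl)carbamate | CC(C)N(C(C)C)C(=O)O[C@@H](Cc1c(OC)cc(O)cc1OC)C(C)(C)O | intermediate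
11 | 4-[(2S)-2,3-dihydroxy-3-methylbutyl]-3,5-dimethoxyphenol | O[C@@H](Cc1c(OC)cc(O)cc1OC)C(C)(C)O | intermediate
12 | 3-[(2S)-2,3-dihydroxy-3-methylbutyl]-6-hydroxy-2,4-dimethoxybenzaldehyde | O[C@@H](Cc1c(OC)cc(O)c(C=O)c1OC)C(C)(C)O | intermediate
13 | ethyl (triphenylphosphoranylidene)acetate | CCOC(=O)C=P(c1ccccc1)(c1ccccc1)c1ccccc1 | starting material
14 | ethyl (2E)-3-{3-[(2S)-2,3-dihydroxy-3-methylbutyl]-6-hydroxy-2,4-dimethoxyphenyl}prop-2-enoate | O[C@@H](Cc1c(OC)cc(O)c(/C=C/C(=O)OCC)c1OC)C(C)(C)O | intermediate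
15 | ethyl (2Z)-3-{3-[(2S)-2,3-dihydroxy-3-methylbutyl]-6-hydroxy-2,4-dimethoxyphenyl}prop-2-enoate | O[C@@H](Cc1c(OC)cc(O)c(/C=C\C(=O)OCC)c1OC)C(C)(C)O | intermediate
16 | 6-[(2S)-2,3-dihydroxy-3-methylbutyl]-5,7-dimethoxy-2H-chromen-2-one ((S)-toddalolactone) | O[C@@H](Cc1c(OC)cc2oc(=O)ccc2c1OC)C(C)(C)O | intermediate
17 | 2-bromo-1,3-dimethoxybenzene | COc1cccc(OC)c1Br | starting material
18 | 1-bromo-3-methylbut-2-ene (prenyl bromide) | CC(C)=CCBr | starting material
19 | 2,6-dimethoxyphenylmagnesium bromide | COc1cccc(OC)c1[Mg]Br | intermediate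
20 | 1,3-dimethoxy-2-(3-methylbut-2-en-1-yl)benzene | COc1cccc(OC)c1CC=C(C)C | intermediate
21 | 2-[3,5-dimethoxy-4-(3-methylbut-2-en-1-yl)phenyl]-4,4,5,5-tetramethyl-1,3,2-dioxaborolane | COc1cc(B2OC(C)(C)C(C)(C)O2)cc(OC)c1CC=C(C)C | intermediate
22 | 3,5-dimethoxy-4-(3-methylbut-2-en-1-yl)phenol | COc1cc(O)cc(OC)c1CC=C(C)C | intermediate
23 | 6-hydroxy-2,4-dimethoxy-3-(3-methylbut-2-en-1-yl)benzaldehyde | COc1cc(O)c(C=O)c(OC)c1CC=C(C)C | intermediate
24 | (triphenylphosphoranylidene)ethenone (Bestmann ylide) | O=C=C=P(c1ccccc1)(c1ccccc1)c1ccccc1 | starting material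
25 | (2S)-1-(5,7-dimethoxy-2-oxo-2H-chromen-6-yl)-3-hydroxy-3-methylbutan-2-yl (triphenylphosphoranylidene)acetate | O=C(C=P(c1ccccc1)(c1ccccc1)c1ccccc1)O[C@@H](Cc1c(OC)cc2oc(=O)ccc2c1OC)C(C)(C)O | intermediate
26 | (2S)-1-(5,7-dimethoxy-2-oxo-2H-chromen-6-yl)-3-hydroxy-3-methylbutan-2-yl (2E)-3-[6-hydroxy-2,4-dimethoxy-3-(3-methylbut-2-en-1-yl)phenyl]prop-2-enoate | COc1cc(O)c(/C=C/C(=O)O[C@@H](Cc2c(OC)cc3oc(=O)ccc3c2OC)C(C)(C)O)c(OC)c1CC=C(C)C | target

## Step count and risks

Total step count: 10 (steps 1–6 for the coumarin diol, steps 7–9 for the aldehyde, step 10 for the union).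
Longest linear sequence: 7 steps (steps 1, 2, 3, 4, 5, 6, 10).

The three steps most likely to fail:

**Step 2 (asymmetric lithiation and acetone trapping).** The risks are competing benzylic or ring lithiation, enolisation of acetone, and erosion of ee. The fallback keeps the polarity-inverted bond construction but uses an achiral acyl-anion equivalent and sets the centre by catalyst-controlled reduction. It sets out from 4 and comes back to the route at 11. Alkoxide 4 is quenched with water instead of the carbamoyl chloride to give 2-(2,6-dimethoxyphenyl)ethan-1-ol F1. Dess–Martin oxidation in CH2Cl2 gives (2,6-dimethoxyphenyl)acetaldehyde F2, and propane-1,3-dithiol with BF3·OEt2 gives 2-[(2,6-dimethoxyphenyl)methyl]-1,3-dithiane F3. n-BuLi in THF at −30 °C gives 2-lithio-2-[(2,6-dimethoxyphenyl)methyl]-1,3-dithiane F4, which adds to acetone 6 to give 2-{2-[(2,6-dimethoxyphenyl)methyl]-1,3-dithian-2-yl}propan-2-ol F5. MeI and CaCO3 in aqueous MeCN unmask 1-(2,6-dimethoxyphenyl)-3-hydroxy-3-methylbutan-2-one F6. Reduction with the oxazaborolidine (R)-1-methyl-3,3-diphenyltetrahydro-1H,3H-pyrrolo[1,2-c][1,3,2]oxazaborole and BH3·SMe2, with the hydroxy-isopropyl group acting as the large substituent, gives (2S)-1-(2,6-dimethoxyphenyl)-3-methylbutane-2,3-diol F7. Borylation as in step 3 with extra B2pin2 gives (2S)-1-[2,6-dimethoxy-4-(4,4,5,5-tetramethyl-1,3,2-dioxaborolan-2-yl)phenyl]-3-methylbutane-2,3-diol F8, and alkaline H2O2 then gives 11.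

**Step 8 (C–H borylation/oxidation in the presence of the prenyl alkene).** The risk is alkene isomerisation or hydroboration by iridium hydride species. The fallback installs the hydroxyl before the alkene and relies on a silyl ether and directed metalation. It sets out from 1 and 18 and comes back at 22. Compound 1 is borylated under the step 3 conditions to 2-(3,5-dimethoxyphenyl)-4,4,5,5-tetramethyl-1,3,2-dioxaborolane F9 and oxidised to 3,5-dimethoxyphenol F10, which can also be bought. TIPSCl and imidazole give (3,5-dimethoxyphenoxy)tri(propan-2-yl)silane F11. n-BuLi in THF at 0 °C lithiates between the two methoxy groups, because the bulky silyl ether shields its own ortho positions, to give {2,6-dimethoxy-4-[tri(propan-2-yl)silyloxy]phenyl}lithium F12. Alkylation with 18 gives [3,5-dimethoxy-4-(3-methylbut-2-en-1-yl)phenoxy]tri(propan-2-yl)silane F13, and Bu4NF in THF gives 22.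

**Step 10 (one-pot esterification/Wittig).** The risks are slow addition of the hindered secondary hydroxyl to 24 and loss of material through the Z-olefin, which lactonises to the prenyl coumarin and returns 16. The fallback makes the ester by plain acylation and the aryl–vinyl bond by palladium-catalysed arylation. It sets out from 16 and 22 and comes back at 26. Compound 16 is acylated on the secondary hydroxyl (acryloyl chloride, Et3N, CH2Cl2, −20 °C) to (2S)-1-(5,7-dimethoxy-2-oxo-2H-chromen-6-yl)-3-hydroxy-3-methylbutan-2-yl prop-2-enoate F14. Compound 22 is iodinated ortho to the hydroxyl (N-iodosuccinimide, CH2Cl2, −40 °C) to 2-iodo-3,5-dimethoxy-4-(3-methylbut-2-en-1-yl)phenol F15. A Heck reaction of these two (Pd(OAc)2, Bu4NCl, NaHCO3, DMF, 70 °C) gives 26 with E geometry.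

Further compounds
F1 | step 2 | 2-(2,6-dimethoxyphenyl)ethan-1-ol | OCCc1c(OC)cccc1OC
F2 | step 2 | (2,6-dimethoxyphenyl)acetaldehyde | O=CCc1c(OC)cccc1OC
F3 | step 2 | 2-[(2,6-dimethoxyphenyl)methyl]-1,3-dithiane | COc1cccc(OC)c1CC1SCCCS1
F4 | step 2 | 2-lithio-2-[(2,6-dimethoxyphenyl)methyl]-1,3-dithiane | COc1cccc(OC)c1CC1([Li])SCCCS1
F5 | step 2 | 2-{2-[(2,6-dimethoxyphenyl)methyl]-1,3-dithian-2-yl}propan-2-ol | COc1cccc(OC)c1CC1(SCCCS1)C(C)(C)O
F6 | step 2 | 1-(2,6-dimethoxyphenyl)-3-hydroxy-3-methylbutan-2-one | COc1cccc(OC)c1CC(=O)C(C)(C)O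
F7 | step 2 | (2S)-1-(2,6-dimethoxyphenyl)-3-methylbutane-2,3-diol | O[C@@H](Cc1c(OC)cccc1OC)C(C)(C)O
F8 | step 2 | (2S)-1-[2,6-dimethoxy-4-(4,4,5,5-tetramethyl-1,3,2-dioxaborolan-2-yl)phenyl]-3-methylbutane-2,3-diol | O[C@@H](Cc1c(OC)cc(B2OC(C)(C)C(C)(C)O2)cc1OC)C(C)(C)O
F9 | step 8 | 2-(3,5-dimethoxyphenyl)-4,4,5,5-tetramethyl-1,3,2-dioxaborolane | COc1cc(B2OC(C)(C)C(C)(C)O2)cc(OC)c1
F10 | step 8 | 3,5-dimethoxyphenol | COc1cc(O)cc(OC)c1
F11 | step 8 | (3,5-dimethoxyphenoxy)tri(propan-2-yl)silane | COc1cc(O[Si](C(C)C)(C(C)C)C(C)C)cc(OC)c1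
F12 | step 8 | {2,6-dimethoxy-4-[tri(propan-2-yl)silyloxy]phenyl}lithium | [Li]c1c(OC)cc(O[Si](C(C)C)(C(C)C)C(C)C)cc1OC
F13 | step 8 | [3,5-dimethoxy-4-(3-methylbut-2-en-1-yl)phenoxy]tri(propan-2-yl)silane | COc1cc(O[Si](C(C)C)(C(C)C)C(C)C)cc(OC)c1CC=C(C)C
F14 | step 10 | (2S)-1-(5,7-dimethoxy-2-oxo-2H-chromen-6-yl)-3-hydroxy-3-methylbutan-2-yl prop-2-enoate | C=CC(=O)O[C@@H](Cc1c(OC)cc2oc(=O)ccc2c1OC)C(C)(C)O
F15 | step 10 | 2-iodo-3,5-dimethoxy-4-(3-methylbut-2-en-1-yl)phenol | COc1cc(O)c(I)c(OC)c1CC=C(C)C
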